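**Plan**

1. Rings are lettered A–H from the 3,5-dihydroxyphenoxy end: A, the dibenzofuran rings B and C, the dioxin-fused ring D, the biaryl rings E and F, ring G, and the terminal 2,4,6-trihydroxyphenoxy ring H. Fourteen hydroxyls travel as methyl ethers and the two on ring D as formyl groups.
2. The retrosynthesis first cuts the ring D–O–ring E ether (SNAr on a fluoro dialdehyde), then the E–F biaryl bond (Suzuki–Miyaura), then the F–G ether (SNAr), and finally takes ring H apart into an aryloxymalonate and dimethyl 3-oxopentanedioate.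
3. This last cut is possible because in ring H the ether carbon C-1 lies between the hydroxyl carbons C-2 and C-6, with the third hydroxyl at C-4. That is the pattern of a malonate carbon between its two carbonyls, closed by a three-carbon ketone unit.
4. The core is cut at the B–C aryl–aryl bond (dehydrogenative coupling), at both dioxin C–O bonds (SNAr, then Ullmann), and at the B–O–C and A–O–B ethers (SNAr, Ullmann).
5. Forward: ring H is built on ring G (steps 1–9) and rings F and E are added (steps 10–16). Rings C, B and A are linked (steps 17–22), ring D is made (steps 23–26) and fused on as the dioxin before the furan is closed (steps 27–30). The halves are then joined, the aldehydes turned into phenols, and the methyl ethers cleaved (steps 31–33).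
6. The target has no stereocentre. The E–F axis carries no descriptor in the target and is not controlled.

Key step: step 6

Step 1
Reactants: 1 2-hydroxy-4,6-dimethoxybenzaldehyde
Product: 2 4,6-dimethoxy-2-(methoxymethoxy)benzaldehyde
Conditions: MOMCl, iPr2NEt, CH2Cl2, 0 °C to rt
Reagents that add atoms: chloromethyl methyl ether, COCCl
Why: Williamson-type O-alkylation of the phenol with the α-chloro ether should mask the hydroxyl as a MOM acetal that survives peracid, carbonate and benzylation.

Step 2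
Reactants: 2 4,6-dimethoxy-2-(methoxymethoxy)benzaldehyde
Product: 4 2,4-dimethoxy-6-(methoxymethoxy)phenol, via aryl formate 3 (not isolated)
Conditions: mCPBA, CH2Cl2, 0 °C to rt; then K2CO3 (cat.), MeOH, rt
Reagents that add atoms: 3-chloroperoxybenzoic acid, OOC(=O)c1cccc(Cl)c1
Why: Baeyer–Villiger (Dakin-type) oxidation, in which the 2,4,6-trioxygenated aryl group should migrate in preference to hydride, followed by mild methanolysis of the formate.

Step 3
Reactants: 4 2,4-dimethoxy-6-(methoxymethoxy)phenol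
Product: 5 2-(benzyloxy)-1,5-dimethoxy-3-(methoxymethoxy)benzene
Conditions: BnBr, K2CO3, DMF, 60 °C
Reagents that add atoms: benzyl bromide, BrCc1ccccc1
Why: Williamson ether synthesis on the only free hydroxyl, the oxygen that will later carry ring F.

Step 4
Reactants: 5 2-(benzyloxy)-1,5-dimethoxy-3-(methoxymethoxy)benzene
Product: 6 2-(benzyloxy)-3,5-dimethoxyphenol
Conditions: HCl (cat.), MeOH, 50 °C
Reagents that add atoms: none
Why: Acid-catalysed transacetalisation should remove the MOM group while benzyl and methyl ethers are inert.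

Step 5
Reactants: 6 2-(benzyloxy)-3,5-dimethoxyphenol; 7 dimethyl bromomalonate
Product: 8 dimethyl 2-[2-(benzyloxy)-3,5-dimethoxyphenoxy]malonate
Conditions: K2CO3, acetone, reflux
Reagents that add atoms: none
Why: Williamson O-alkylation, the unhindered phenoxide displacing bromide from the doubly activated carbon, so the hindered ether of ring H is made by simple SN2 chemistry.

Step 6
Reactants: 8 dimethyl 2-[2-(benzyloxy)-3,5-dimethoxyphenoxy]malonate; 9 dimethyl 3-oxopentanedioate
Product: 11 dimethyl 5-[2-(benzyloxy)-3,5-dimethoxyphenoxy]-2,4,6-trihydroxyisophthalate, via acyclic Claisen adduct 10 (not isolated)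
Conditions: NaOMe, MeOH, reflux (9 added slowly); then aq. HCl, 0 °C
Reagents that add atoms: none
Why: Methoxide deprotonates 9 at a methylene carbon and this enolate acylates on one ester carbonyl of 8 in an intermolecular Claisen condensation to give the open-chain adduct 10; the second methylene of the oxopentanedioate unit then attacks the remaining malonate ester, and threefold enolisation of the resulting cyclohexane-1,3,5-trione gives benzene ring H with the aryl ether already on the carbon between two hydroxyls. The closest known reaction is the classical base-mediated condensation of a malonic ester with an acetonedicarboxylic ester to a 2,4,6-trihydroxyisophthalate, run here with a 2-aryloxy-substituted malonate. Ring H is the only ring closed, and it closes by a Dieckmann-type (intramolecular Claisen) 6-exo-trig acyl substitution that forms the second C–C bond. No stereocentre is formed. The step needs C-acylation to win over O-acylation and the crossed condensation to win over self-condensation of 9: both partners are symmetric so no regiochemical question arises, slow addition keeps free 9 low, O-acyl products revert under methoxide in methanol (methyl esters, so transesterification is degenerate), and the product leaves all equilibria as its aromatic phenoxide salt.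

Step 7
Reactants: 11 dimethyl 5-[2-(benzyloxy)-3,5-dimethoxyphenoxy]-2,4,6-trihydroxyisophthalate
Product: 13 2-[2-(benzyloxy)-3,5-dimethoxyphenoxy]benzene-1,3,5-triol, via isophthalic diacid 12 (not isolated)
Conditions: NaOH, H2O–MeOH, reflux, argon; then HCl to pH 2, 70 °C
Reagents that add atoms: none
Why: Ester saponification followed by decarboxylation of the 2,4,6-trihydroxybenzoic acid units, which lose CO2 readily through their ipso-protonated keto tautomers.

Step 8
Reactants: 13 2-[2-(benzyloxy)-3,5-dimethoxyphenoxy]benzene-1,3,5-triol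
Product: 14 2-[2-(benzyloxy)-3,5-dimethoxyphenoxy]-1,3,5-trimethoxybenzene
Conditions: Me2SO4, K2CO3, acetone, reflux
Reagents that add atoms: dimethyl sulfate, COS(=O)(=O)OC
Why: Williamson O-methylation under the conditions (dimethyl sulfate, carbonate, acetone) that give phloroglucinol ethers rather than C-methylated products.

Step 9
Reactants: 14 2-[2-(benzyloxy)-3,5-dimethoxyphenoxy]-1,3,5-trimethoxybenzene
Product: 15 2,4-dimethoxy-6-(2,4,6-trimethoxyphenoxy)phenol
Conditions: H2 (1 atm), Pd/C, EtOAc–MeOH, rt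
Reagents that add atoms: none
Why: Catalytic hydrogenolysis of the benzyl ether should free the central hydroxyl of ring G without touching methyl or diaryl ethers.

Step 10
Reactants: 15 2,4-dimethoxy-6-(2,4,6-trimethoxyphenoxy)phenol; 16 2-fluoro-4,6-dimethoxybenzaldehyde
Product: 17 2-[2,4-dimethoxy-6-(2,4,6-trimethoxyphenoxy)phenoxy]-4,6-dimethoxybenzaldehyde
Conditions: Cs2CO3, DMF, 110 °C
Reagents that add atoms: none
Why: Nucleophilic aromatic substitution (SNAr), in which the ortho-formyl group stabilises the Meisenheimer intermediate and both methoxy groups sit meta to fluorine, so the hindered phenoxide should displace fluoride and form the F–G ether.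

Step 11
Reactants: 17 2-[2,4-dimethoxy-6-(2,4,6-trimethoxyphenoxy)phenoxy]-4,6-dimethoxybenzaldehyde
Product: 19 2-[2,4-dimethoxy-6-(2,4,6-trimethoxyphenoxy)phenoxy]-4,6-dimethoxyphenol, via aryl formate 18 (not isolated)
Conditions: mCPBA, CH2Cl2, 0 °C to rt; then K2CO3 (cat.), MeOH, rt
Reagents that add atoms: 3-chloroperoxybenzoic acid, OOC(=O)c1cccc(Cl)c1
Why: Baeyer–Villiger oxidation of an aldehyde flanked by two ether oxygens and para to a third should give the formate by aryl migration, and methanolysis leaves a phenol at the future biaryl carbon of ring F.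

Step 12
Reactants: 19 2-[2,4-dimethoxy-6-(2,4,6-trimethoxyphenoxy)phenoxy]-4,6-dimethoxyphenol
Product: 20 2-[2,4-dimethoxy-6-(2,4,6-trimethoxyphenoxy)phenoxy]-4,6-dimethoxyphenyl trifluoromethanesulfonate
Conditions: Tf2O, pyridine, CH2Cl2, 0 °C
Reagents that add atoms: trifluoromethanesulfonic anhydride, O=S(=O)(OS(=O)(=O)C(F)(F)F)C(F)(F)F
Why: O-Sulfonylation of the phenol should turn this oxygen into a triflate leaving group for cross-coupling.

Step 13
Reactants: 21 3,5-dimethoxyphenol
Product: 22 1,3-dimethoxy-5-(methoxymethoxy)benzene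
Conditions: MOMCl, iPr2NEt, CH2Cl2, 0 °C to rt
Reagents that add atoms: chloromethyl methyl ether, COCCl
Why: Williamson-type MOM protection installs both the director for the next step and the later handle on the ring E oxygen.

Step 14
Reactants: 22 1,3-dimethoxy-5-(methoxymethoxy)benzene
Product: 24 2-[2,4-dimethoxy-6-(methoxymethoxy)phenyl]-4,4,5,5-tetramethyl-1,3,2-dioxaborolane, via aryllithium 23 (not isolated)
Conditions: n-BuLi, THF, 0 °C; then iPrOBpin, −78 °C to rt; aq. NH4Cl
Reagents that add atoms: 2-isopropoxy-4,4,5,5-tetramethyl-1,3,2-dioxaborolane, CC(C)OB1OC(C)(C)C(C)(C)O1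
Why: Directed ortho-metalation, in which the MOM acetal is the stronger director so that lithiation should occur at one of the two equivalent positions between OMOM and OMe, followed by trapping with the boron electrophile.

Step 15
Reactants: 20 2-[2,4-dimethoxy-6-(2,4,6-trimethoxyphenoxy)phenoxy]-4,6-dimethoxyphenyl trifluoromethanesulfonate; 24 2-[2,4-dimethoxy-6-(methoxymethoxy)phenyl]-4,4,5,5-tetramethyl-1,3,2-dioxaborolane
Product: 25 2-[2,4-dimethoxy-6-(2,4,6-trimethoxyphenoxy)phenoxy]-2',4,4',6-tetramethoxy-6'-(methoxymethoxy)-1,1'-biphenyl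
Conditions: Pd(OAc)2, SPhos, K3PO4, toluene–H2O, 100 °C
Reagents that add atoms: none
Why: Suzuki–Miyaura coupling with a bulky dialkylbiarylphosphine, the ligand class established for tetra-ortho-substituted biaryls, should form the E–F bond.

Step 16
Reactants: 25 2-[2,4-dimethoxy-6-(2,4,6-trimethoxyphenoxy)phenoxy]-2',4,4',6-tetramethoxy-6'-(methoxymethoxy)-1,1'-biphenyl
Product: 26 2'-[2,4-dimethoxy-6-(2,4,6-trimethoxyphenoxy)phenoxy]-4,4',6,6'-tetramethoxy-[1,1'-biphenyl]-2-ol
Conditions: HCl (cat.), MeOH–THF, 50 °C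
Reagents that add atoms: none
Why: Acid-catalysed MOM acetal cleavage should free the single ring E hydroxyl that will bond to ring D.

Step 17
Reactants: 27 2-bromo-3-methoxyphenol
Product: 28 2-bromo-1-methoxy-3-(methoxymethoxy)benzene
Conditions: MOMCl, iPr2NEt, CH2Cl2, 0 °C to rt
Reagents that add atoms: chloromethyl methyl ether, COCCl
Why: Williamson-type MOM protection distinguishes the future dioxin oxygen of ring C from the methoxy group.

Step 18
Reactants: 28 2-bromo-1-methoxy-3-(methoxymethoxy)benzene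
Product: 30 4-bromo-3-methoxy-5-(methoxymethoxy)phenol, via pinacol boronate 29 (not isolated)
Conditions: [Ir(OMe)(cod)]2 (cat.), 4,4'-di-tert-butyl-2,2'-bipyridine, B2pin2, THF, 80 °C; then aq. KHSO5 (Oxone), acetone, 0 °C
Reagents that add atoms: potassium peroxymonosulfate, [K+].[O-]S(=O)(=O)OO
Why: Iridium-catalysed aromatic C–H borylation is sterically controlled and should hit the only C–H without an ortho substituent (meta to both oxygens, para to bromine), and oxidation of the C–B bond then gives the phenol.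

Step 19
Reactants: 30 4-bromo-3-methoxy-5-(methoxymethoxy)phenol; 16 2-fluoro-4,6-dimethoxybenzaldehyde
Product: 31 2-[4-bromo-3-methoxy-5-(methoxymethoxy)phenoxy]-4,6-dimethoxybenzaldehyde
Conditions: K2CO3, DMF, 100 °C
Reagents that add atoms: none
Why: SNAr of the unhindered phenoxide on the ortho-formyl-activated fluoride should form the B–O–C ether without any metal that could touch the aryl bromide.

Step 20
Reactants: 31 2-[4-bromo-3-methoxy-5-(methoxymethoxy)phenoxy]-4,6-dimethoxybenzaldehyde
Product: 33 2-[4-bromo-3-methoxy-5-(methoxymethoxy)phenoxy]-4,6-dimethoxyphenol, via aryl formate 32 (not isolated)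
Conditions: mCPBA, CH2Cl2, 0 °C to rt; then K2CO3 (cat.), MeOH, rt
Reagents that add atoms: 3-chloroperoxybenzoic acid, OOC(=O)c1cccc(Cl)c1
Why: Baeyer–Villiger oxidation of the trioxygenated benzaldehyde followed by formate methanolysis should place the hydroxyl of ring B that is to carry ring A.

Step 21
Reactants: 33 2-[4-bromo-3-methoxy-5-(methoxymethoxy)phenoxy]-4,6-dimethoxyphenol; 34 1-iodo-3,5-dimethoxybenzene
Product: 35 2-bromo-5-[2-(3,5-dimethoxyphenoxy)-3,5-dimethoxyphenoxy]-1-methoxy-3-(methoxymethoxy)benzene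
Conditions: CuI (cat.), picolinic acid, K3PO4, DMSO, 85 °C
Reagents that add atoms: none
Why: Ullmann diaryl ether synthesis under ligand-accelerated copper catalysis, a system suited to di-ortho-substituted phenols, should couple at the unhindered aryl iodide while the doubly ortho-substituted aryl bromide stays intact.

Step 22
Reactants: 35 2-bromo-5-[2-(3,5-dimethoxyphenoxy)-3,5-dimethoxyphenoxy]-1-methoxy-3-(methoxymethoxy)benzene
Product: 36 2-bromo-5-[2-(3,5-dimethoxyphenoxy)-3,5-dimethoxyphenoxy]-3-methoxyphenol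
Conditions: HCl (cat.), MeOH–THF, 50 °C
Reagents that add atoms: none
Why: Acid-catalysed MOM cleavage should free the ring C hydroxyl next to bromine, the nucleophile for the dioxin construction.

Step 23
Reactants: 37 2,6-difluorophenol
Product: 38 2-(benzyloxy)-1,3-difluorobenzene
Conditions: BnBr, K2CO3, DMF, rt
Reagents that add atoms: benzyl bromide, BrCc1ccccc1
Why: Williamson ether synthesis protects the future central dioxin oxygen of ring D so that the ring can act as an electrophile.

Step 24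
Reactants: 38 2-(benzyloxy)-1,3-difluorobenzene
Product: 40 3-(benzyloxy)-2,4-difluorobenzaldehyde, via aryllithium 39 (not isolated)
Conditions: LDA, THF, −78 °C; then DMF; aq. NH4Cl
Reagents that add atoms: N,N-dimethylformamide, CN(C)C=O
Why: Fluorine-directed ortho-lithiation followed by formylation with DMF, LDA removing the most acidic ring proton next to fluorine at one of two equivalent positions.

Step 25
Reactants: 40 3-(benzyloxy)-2,4-difluorobenzaldehyde
Product: 41 2-(benzyloxy)-4-(dimethoxymethyl)-1,3-difluorobenzene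
Conditions: HC(OMe)3, TsOH (cat.), MeOH, rt
Reagents that add atoms: trimethyl orthoformate, COC(OC)OC
Why: Acid-catalysed acetalisation should mask the aldehyde against the second lithiation.

Step 26
Reactants: 41 2-(benzyloxy)-4-(dimethoxymethyl)-1,3-difluorobenzene
Product: 44 5-(benzyloxy)-4,6-difluoroisophthalaldehyde, via aryllithium 42 (not isolated), via formyl acetal 43 (not isolated)
Conditions: LDA, THF, −78 °C; then DMF; then 2 M HCl, THF, rt
Reagents that add atoms: N,N-dimethylformamide, CN(C)C=O; water, O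
Why: A second fluorine-directed ortho-lithiation and DMF formylation at the only remaining position next to fluorine (the acetal being a weak director), followed by acetal hydrolysis on acidic work-up, should give the symmetric dialdehyde.

Step 27
Reactants: 36 2-bromo-5-[2-(3,5-dimethoxyphenoxy)-3,5-dimethoxyphenoxy]-3-methoxyphenol; 44 5-(benzyloxy)-4,6-difluoroisophthalaldehyde
Product: 45 5-(benzyloxy)-4-{2-bromo-5-[2-(3,5-dimethoxyphenoxy)-3,5-dimethoxyphenoxy]-3-methoxyphenoxy}-6-fluoroisophthalaldehyde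
Conditions: K2CO3, DMF, 0 °C to rt (44 in slight excess)
Reagents that add atoms: none
Why: SNAr, in which each fluorine of 44 is activated by one ortho- and one para-formyl group, the two are equivalent, and the first aryloxy group should deactivate the ring enough to stop at monosubstitution.

Step 28
Reactants: 45 5-(benzyloxy)-4-{2-bromo-5-[2-(3,5-dimethoxyphenoxy)-3,5-dimethoxyphenoxy]-3-methoxyphenoxy}-6-fluoroisophthalaldehyde
Product: 46 4-{2-bromo-5-[2-(3,5-dimethoxyphenoxy)-3,5-dimethoxyphenoxy]-3-methoxyphenoxy}-6-fluoro-5-hydroxyisophthalaldehyde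
Conditions: BCl3, pentamethylbenzene, CH2Cl2, −78 °C; then aq. work-up
Reagents that add atoms: none
Why: Lewis-acid debenzylation with BCl3, the benzyl cation being trapped by pentamethylbenzene (Friedel–Crafts scavenging), should spare the electron-rich rings, the methyl ethers and the aryl bromide at low temperature.

Step 29
Reactants: 46 4-{2-bromo-5-[2-(3,5-dimethoxyphenoxy)-3,5-dimethoxyphenoxy]-3-methoxyphenoxy}-6-fluoro-5-hydroxyisophthalaldehyde
Product: 47 8-[2-(3,5-dimethoxyphenoxy)-3,5-dimethoxyphenoxy]-4-fluoro-6-methoxydibenzo[b,e][1,4]dioxine-1,3-dicarbaldehyde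
Conditions: CuI, N,N-dimethylglycine, Cs2CO3, 1,4-dioxane, 100 °C, high dilution
Reagents that add atoms: none
Why: Intramolecular Ullmann etherification should close the six-membered dioxin ring in the only possible orientation, because the oxygen on the central carbon of ring D attacks the brominated carbon of ring C and the unactivated ipso carbon of ring C rules out Smiles scrambling.

Step 30
Reactants: 47 8-[2-(3,5-dimethoxyphenoxy)-3,5-dimethoxyphenoxy]-4-fluoro-6-methoxydibenzo[b,e][1,4]dioxine-1,3-dicarbaldehyde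
Product: 48 ring A–D fluoro dialdehyde (47 with dioxine C-9 bonded to C-6 of the pendant 2-(3,5-dimethoxyphenoxy)-3,5-dimethoxyphenoxy ring; furan closed)
Conditions: Pd(OAc)2 (1.5 equiv), AcOH–CF3CO2H, 80 °C, argon
Reagents that add atoms: none
Why: Palladium-mediated dehydrogenative (double C–H) biaryl coupling of a diaryl ether to a dibenzofuran, in which ring B has a single free ortho position and palladation on ring C should prefer C-9 (para to the methoxy group and flanked by the planar ring-fused dioxin oxygen) over C-7 (shielded by the methoxy group).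

Step 31
Reactants: 48 ring A–D fluoro dialdehyde; 26 2'-[2,4-dimethoxy-6-(2,4,6-trimethoxyphenoxy)phenoxy]-4,4',6,6'-tetramethoxy-[1,1'-biphenyl]-2-ol
Product: 49 ring A–H dialdehyde (48 with fluorine replaced by the biphenyl-2-yloxy group of 26)
Conditions: Cs2CO3, DMF, 70 °C
Reagents that add atoms: none
Why: SNAr, in which the last fluorine is still ortho and para to formyl groups and should be displaced by the phenoxide of 26, joining the halves at the D–O–E ether.

Step 32
Reactants: 49 ring A–H dialdehyde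
Product: 51 ring A–H tetradecamethyl ether diol (49 with each CHO replaced by OH), via bis-formate 50 (not isolated)
Conditions: mCPBA (2.5 equiv), CH2Cl2, 0 °C; then K2CO3 (cat.), MeOH, argon, rt
Reagents that add atoms: 3-chloroperoxybenzoic acid, OOC(=O)c1cccc(Cl)c1
Why: Twofold Baeyer–Villiger oxidation, in which each formyl group sits ortho and para to an aryl ether oxygen so that aryl migration to the bis-formate is expected, followed by methanolysis to free the two hydroxyls of ring D.

Step 33
Reactants: 51 ring A–H tetradecamethyl ether diol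
Product: 52 CNP0192765.0 (target)
Conditions: BBr3 (excess), CH2Cl2, −78 °C to rt; then MeOH–H2O, argon
Reagents that add atoms: none
Why: Lewis-acid cleavage of all fourteen aryl methyl ethers by BBr3, to which the diaryl ethers, the dioxin and the furan are inert, should release the target with its sixteen hydroxyls.

**Compound list**

1 | 2-hydroxy-4,6-dimethoxybenzaldehyde | O=Cc1c(O)cc(OC)cc1OC | starting material
2 | 4,6-dimethoxy-2-(methoxymethoxy)benzaldehyde | O=Cc1c(OCOC)cc(OC)cc1OC | intermediate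
3 | 2,4-dimethoxy-6-(methoxymethoxy)phenyl formate | O=COc1c(OCOC)cc(OC)cc1OC | intermediate
4 | 2,4-dimethoxy-6-(methoxymethoxy)phenol | Oc1c(OCOC)cc(OC)cc1OC | intermediate
5 | 2-(benzyloxy)-1,5-dimethoxy-3-(methoxymethoxy)benzene | COCOc1cc(OC)cc(OC)c1OCc1ccccc1 | intermediate
6 | 2-(benzyloxy)-3,5-dimethoxyphenol | Oc1cc(OC)cc(OC)c1OCc1ccccc1 | intermediate
7 | dimethyl bromomalonate | COC(=O)C(Br)C(=O)OC | starting material
8 | dimethyl 2-[2-(benzyloxy)-3,5-dimethoxyphenoxy]malonate | COC(=O)C(Oc1cc(OC)cc(OC)c1OCc1ccccc1)C(=O)OC | intermediate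
9 | dimethyl 3-oxopentanedioate | COC(=O)CC(=O)CC(=O)OC | starting material
10 | dimethyl 2-[2-(benzyloxy)-3,5-dimethoxyphenoxy]-4-(methoxycarbonyl)-3,5-dioxoheptanedioate | COC(=O)C(Oc1cc(OC)cc(OC)c1OCc1ccccc1)C(=O)C(C(=O)OC)C(=O)CC(=O)OC | intermediate
11 | dimethyl 5-[2-(benzyloxy)-3,5-dimethoxyphenoxy]-2,4,6-trihydroxyisophthalate | COC(=O)c1c(O)c(Oc2cc(OC)cc(OC)c2OCc2ccccc2)c(O)c(C(=O)OC)c1O | intermediate
12 | 5-[2-(benzyloxy)-3,5-dimethoxyphenoxy]-2,4,6-trihydroxyisophthalic acid | OC(=O)c1c(O)c(Oc2cc(OC)cc(OC)c2OCc2ccccc2)c(O)c(C(=O)O)c1O | intermediate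
13 | 2-[2-(benzyloxy)-3,5-dimethoxyphenoxy]benzene-1,3,5-triol | Oc1cc(O)c(Oc2cc(OC)cc(OC)c2OCc2ccccc2)c(O)c1 | intermediate
14 | 2-[2-(benzyloxy)-3,5-dimethoxyphenoxy]-1,3,5-trimethoxybenzene | COc1cc(OC)c(Oc2cc(OC)cc(OC)c2OCc2ccccc2)c(OC)c1 | intermediate
15 | 2,4-dimethoxy-6-(2,4,6-trimethoxyphenoxy)phenol | COc1cc(OC)c(Oc2cc(OC)cc(OC)c2O)c(OC)c1 | intermediate
16 | 2-fluoro-4,6-dimethoxybenzaldehyde | O=Cc1c(F)cc(OC)cc1OC | starting material
17 | 2-[2,4-dimethoxy-6-(2,4,6-trimethoxyphenoxy)phenoxy]-4,6-dimethoxybenzaldehyde | O=Cc1c(Oc2c(OC)cc(OC)cc2Oc2c(OC)cc(OC)cc2OC)cc(OC)cc1OC | intermediate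
18 | 2-[2,4-dimethoxy-6-(2,4,6-trimethoxyphenoxy)phenoxy]-4,6-dimethoxyphenyl formate | O=COc1c(Oc2c(OC)cc(OC)cc2Oc2c(OC)cc(OC)cc2OC)cc(OC)cc1OC | intermediate
19 | 2-[2,4-dimethoxy-6-(2,4,6-trimethoxyphenoxy)phenoxy]-4,6-dimethoxyphenol | Oc1c(Oc2c(OC)cc(OC)cc2Oc2c(OC)cc(OC)cc2OC)cc(OC)cc1OC | intermediate
20 | 2-[2,4-dimethoxy-6-(2,4,6-trimethoxyphenoxy)phenoxy]-4,6-dimethoxyphenyl trifluoromethanesulfonate | O=S(=O)(Oc1c(Oc2c(OC)cc(OC)cc2Oc2c(OC)cc(OC)cc2OC)cc(OC)cc1OC)C(F)(F)F | intermediate
21 | 3,5-dimethoxyphenol | COc1cc(O)cc(OC)c1 | starting material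
22 | 1,3-dimethoxy-5-(methoxymethoxy)benzene | COCOc1cc(OC)cc(OC)c1 | intermediate
23 | [2,4-dimethoxy-6-(methoxymethoxy)phenyl]lithium | COCOc1cc(OC)cc(OC)c1[Li] | intermediate
24 | 2-[2,4-dimethoxy-6-(methoxymethoxy)phenyl]-4,4,5,5-tetramethyl-1,3,2-dioxaborolane | COCOc1cc(OC)cc(OC)c1B1OC(C)(C)C(C)(C)O1 | intermediate
25 | 2-[2,4-dimethoxy-6-(2,4,6-trimethoxyphenoxy)phenoxy]-2',4,4',6-tetramethoxy-6'-(methoxymethoxy)-1,1'-biphenyl | COCOc1cc(OC)cc(OC)c1-c1c(Oc2c(OC)cc(OC)cc2Oc2c(OC)cc(OC)cc2OC)cc(OC)cc1OC | intermediate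
26 | 2'-[2,4-dimethoxy-6-(2,4,6-trimethoxyphenoxy)phenoxy]-4,4',6,6'-tetramethoxy-[1,1'-biphenyl]-2-ol | Oc1cc(OC)cc(OC)c1-c1c(Oc2c(OC)cc(OC)cc2Oc2c(OC)cc(OC)cc2OC)cc(OC)cc1OC | intermediate
27 | 2-bromo-3-methoxyphenol | COc1cccc(O)c1Br | starting material
28 | 2-bromo-1-methoxy-3-(methoxymethoxy)benzene | COCOc1cccc(OC)c1Br | intermediate
29 | 2-[4-bromo-3-methoxy-5-(methoxymethoxy)phenyl]-4,4,5,5-tetramethyl-1,3,2-dioxaborolane | COCOc1cc(B2OC(C)(C)C(C)(C)O2)cc(OC)c1Br | intermediate
30 | 4-bromo-3-methoxy-5-(methoxymethoxy)phenol | COCOc1cc(O)cc(OC)c1Br | intermediate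
31 | 2-[4-bromo-3-methoxy-5-(methoxymethoxy)phenoxy]-4,6-dimethoxybenzaldehyde | O=Cc1c(Oc2cc(OC)c(Br)c(OCOC)c2)cc(OC)cc1OC | intermediate
32 | 2-[4-bromo-3-methoxy-5-(methoxymethoxy)phenoxy]-4,6-dimethoxyphenyl formate | O=COc1c(Oc2cc(OC)c(Br)c(OCOC)c2)cc(OC)cc1OC | intermediate
33 | 2-[4-bromo-3-methoxy-5-(methoxymethoxy)phenoxy]-4,6-dimethoxyphenol | Oc1c(Oc2cc(OC)c(Br)c(OCOC)c2)cc(OC)cc1OC | intermediate
34 | 1-iodo-3,5-dimethoxybenzene | COc1cc(I)cc(OC)c1 | starting material
35 | 2-bromo-5-[2-(3,5-dimethoxyphenoxy)-3,5-dimethoxyphenoxy]-1-methoxy-3-(methoxymethoxy)benzene | COCOc1cc(Oc2cc(OC)cc(OC)c2Oc2cc(OC)cc(OC)c2)cc(OC)c1Br | intermediate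
36 | 2-bromo-5-[2-(3,5-dimethoxyphenoxy)-3,5-dimethoxyphenoxy]-3-methoxyphenol | Oc1cc(Oc2cc(OC)cc(OC)c2Oc2cc(OC)cc(OC)c2)cc(OC)c1Br | intermediate
37 | 2,6-difluorophenol | Oc1c(F)cccc1F | starting material
38 | 2-(benzyloxy)-1,3-difluorobenzene | Fc1cccc(F)c1OCc1ccccc1 | intermediate
39 | [3-(benzyloxy)-2,4-difluorophenyl]lithium | [Li]c1ccc(F)c(OCc2ccccc2)c1F | intermediate
40 | 3-(benzyloxy)-2,4-difluorobenzaldehyde | O=Cc1ccc(F)c(OCc2ccccc2)c1F | intermediate
41 | 2-(benzyloxy)-4-(dimethoxymethyl)-1,3-difluorobenzene | COC(OC)c1ccc(F)c(OCc2ccccc2)c1F | intermediate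
42 | [4-(benzyloxy)-5-(dimethoxymethyl)-2,4-difluorophenyl]lithium, i.e. the 5-lithio derivative of 41 (lithium next to the fluorine remote from the acetal) | COC(OC)c1cc([Li])c(F)c(OCc2ccccc2)c1F | intermediate
43 | 3-(benzyloxy)-5-(dimethoxymethyl)-2,4-difluorobenzaldehyde | COC(OC)c1cc(C=O)c(F)c(OCc2ccccc2)c1F | intermediate
44 | 5-(benzyloxy)-4,6-difluoroisophthalaldehyde | O=Cc1cc(C=O)c(F)c(OCc2ccccc2)c1F | intermediate
45 | 5-(benzyloxy)-4-{2-bromo-5-[2-(3,5-dimethoxyphenoxy)-3,5-dimethoxyphenoxy]-3-methoxyphenoxy}-6-fluoroisophthalaldehyde | COc1cc(OC)cc(Oc2c(Oc3cc(OC)c(Br)c(Oc4c(C=O)cc(C=O)c(F)c4OCc4ccccc4)c3)cc(OC)cc2OC)c1 | intermediate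
46 | 4-{2-bromo-5-[2-(3,5-dimethoxyphenoxy)-3,5-dimethoxyphenoxy]-3-methoxyphenoxy}-6-fluoro-5-hydroxyisophthalaldehyde | COc1cc(OC)cc(Oc2c(Oc3cc(OC)c(Br)c(Oc4c(C=O)cc(C=O)c(F)c4O)c3)cc(OC)cc2OC)c1 | intermediate
47 | 8-[2-(3,5-dimethoxyphenoxy)-3,5-dimethoxyphenoxy]-4-fluoro-6-methoxydibenzo[b,e][1,4]dioxine-1,3-dicarbaldehyde | COc1cc(OC)cc(Oc2c(Oc3cc(OC)c4Oc5c(F)c(C=O)cc(C=O)c5Oc4c3)cc(OC)cc2OC)c1 | intermediate
48 | ring A–D fluoro dialdehyde (47 with dioxine C-9 bonded to C-6 of the pendant aryloxy ring; furan closed) | COc1cc(OC)cc(Oc2c3oc4cc(OC)c5Oc6c(F)c(C=O)cc(C=O)c6Oc5c4c3c(OC)cc2OC)c1 | intermediate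
49 | ring A–H dialdehyde (48 with fluorine replaced by the biphenyl-2-yloxy group of 26) | COc1cc(OC)cc(Oc2c3oc4cc(OC)c5Oc6c(Oc7cc(OC)cc(OC)c7-c7c(Oc8c(OC)cc(OC)cc8Oc8c(OC)cc(OC)cc8OC)cc(OC)cc7OC)c(C=O)cc(C=O)c6Oc5c4c3c(OC)cc2OC)c1 | intermediate
50 | ring A–H bis-formate (49 with each CHO replaced by OCHO) | COc1cc(OC)cc(Oc2c3oc4cc(OC)c5Oc6c(Oc7cc(OC)cc(OC)c7-c7c(Oc8c(OC)cc(OC)cc8Oc8c(OC)cc(OC)cc8OC)cc(OC)cc7OC)c(OC=O)cc(OC=O)c6Oc5c4c3c(OC)cc2OC)c1 | intermediate
51 | ring A–H tetradecamethyl ether diol (49 with each CHO replaced by OH) | COc1cc(OC)cc(Oc2c3oc4cc(OC)c5Oc6c(Oc7cc(OC)cc(OC)c7-c7c(Oc8c(OC)cc(OC)cc8Oc8c(OC)cc(OC)cc8OC)cc(OC)cc7OC)c(O)cc(O)c6Oc5c4c3c(OC)cc2OC)c1 | intermediate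
52 | CNP0192765.0 | Oc1cc(O)cc(Oc2c3oc4cc(O)c5Oc6c(Oc7cc(O)cc(O)c7-c7c(Oc8c(O)cc(O)cc8Oc8c(O)cc(O)cc8O)cc(O)cc7O)c(O)cc(O)c6Oc5c4c3c(O)cc2O)c1 | target

**Count and risks**

Total step count: 33. Longest linear sequence: 17 steps (steps 1–12, 15, 16, 31, 32, 33).

The three steps most likely to fail are these.

Step 6 (ring H by double Claisen condensation). The enolate of 9 may condense with itself or be acylated on oxygen, or the α-aryloxy β-keto ester may suffer retro-Claisen cleavage before the ring closes, so that no aromatic product accumulates. The fallback abandons ring construction and makes the G–O–H ether by substitution. It sets out from 16, which is treated with commercial 2,4,6-trimethoxyphenol F1 (Cs2CO3, DMF, 110 °C) in an SNAr reaction to give 4,6-dimethoxy-2-(2,4,6-trimethoxyphenoxy)benzaldehyde F2. Baeyer–Villiger oxidation of F2 with mCPBA gives 2,4-dimethoxy-6-(2,4,6-trimethoxyphenoxy)phenyl formate F3, and methanolysis of F3 comes back to the route at 15.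

Step 30 (furan closure by double C–H coupling). Palladation of the deactivated ring C may be slow, may occur at C-7 instead of C-9, or may be overtaken by protodepalladation and intermolecular coupling of ring A. The fallback fixes the site with a halogen before ring D is attached. It sets out from 36: amine-catalysed ortho-bromination of the free phenol (NBS, iPr2NH cat., CH2Cl2, 0 °C) should give 2,6-dibromo-3-[2-(3,5-dimethoxyphenoxy)-3,5-dimethoxyphenoxy]-5-methoxyphenol F4. Intramolecular direct arylation under zerovalent palladium catalysis (Pd(OAc)2, PCy3·HBF4, K2CO3, DMA, 110 °C) can only cyclise from the bromide ortho to the ether and should give 2-bromo-6-(3,5-dimethoxyphenoxy)-3,7,9-trimethoxydibenzo[b,d]furan-1-ol F5. SNAr of F5 on 44 (K2CO3, DMF) gives 5-(benzyloxy)-4-{[2-bromo-6-(3,5-dimethoxyphenoxy)-3,7,9-trimethoxydibenzo[b,d]furan-1-yl]oxy}-6-fluoroisophthalaldehyde F6. Debenzylation (BCl3, pentamethylbenzene) gives 4-{[2-bromo-6-(3,5-dimethoxyphenoxy)-3,7,9-trimethoxydibenzo[b,d]furan-1-yl]oxy}-6-fluoro-5-hydroxyisophthalaldehyde F7, and intramolecular Ullmann etherification of F7 (CuI, N,N-dimethylglycine, Cs2CO3) comes back to the route at 48.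

Step 15 (tetra-ortho-substituted Suzuki–Miyaura coupling). Oxidative addition into the hindered, electron-rich triflate and transmetalation of the di-ortho-oxygenated boronate may both be slow, so protodeboronation can consume the nucleophile. The fallback is a Negishi coupling, which avoids the boronate altogether. It sets out from 22: lithiation as in step 14 gives 23, and transmetalation with ZnCl2 (THF, 0 °C) gives chloro[2,4-dimethoxy-6-(methoxymethoxy)phenyl]zinc F8. Coupling of F8 with 20 (Pd2(dba)3, SPhos, THF, 65 °C) comes back to the route at 25.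

**Further compounds**

F1 | step 6 | 2,4,6-trimethoxyphenol | COc1cc(OC)c(O)c(OC)c1
F2 | step 6 | 4,6-dimethoxy-2-(2,4,6-trimethoxyphenoxy)benzaldehyde | O=Cc1c(Oc2c(OC)cc(OC)cc2OC)cc(OC)cc1OC
F3 | step 6 | 2,4-dimethoxy-6-(2,4,6-trimethoxyphenoxy)phenyl formate | O=COc1c(Oc2c(OC)cc(OC)cc2OC)cc(OC)cc1OC
F4 | step 30 | 2,6-dibromo-3-[2-(3,5-dimethoxyphenoxy)-3,5-dimethoxyphenoxy]-5-methoxyphenol | COc1cc(OC)cc(Oc2c(Oc3cc(OC)c(Br)c(O)c3Br)cc(OC)cc2OC)c1
F5 | step 30 | 2-bromo-6-(3,5-dimethoxyphenoxy)-3,7,9-trimethoxydibenzo[b,d]furan-1-ol | COc1cc(OC)cc(Oc2c3oc4cc(OC)c(Br)c(O)c4c3c(OC)cc2OC)c1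
F6 | step 30 | 5-(benzyloxy)-4-{[2-bromo-6-(3,5-dimethoxyphenoxy)-3,7,9-trimethoxydibenzo[b,d]furan-1-yl]oxy}-6-fluoroisophthalaldehyde | COc1cc(OC)cc(Oc2c3oc4cc(OC)c(Br)c(Oc5c(C=O)cc(C=O)c(F)c5OCc5ccccc5)c4c3c(OC)cc2OC)c1
F7 | step 30 | 4-{[2-bromo-6-(3,5-dimethoxyphenoxy)-3,7,9-trimethoxydibenzo[b,d]furan-1-yl]oxy}-6-fluoro-5-hydroxyisophthalaldehyde | COc1cc(OC)cc(Oc2c3oc4cc(OC)c(Br)c(Oc5c(C=O)cc(C=O)c(F)c5O)c4c3c(OC)cc2OC)c1
F8 | step 15 | chloro[2,4-dimethoxy-6-(methoxymethoxy)phenyl]zinc | COCOc1cc(OC)cc(OC)c1[Zn]Cl
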